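**Assumptions.** (2S)-(–)-Hesperetin, the aglycone of citrus hesperidin, is bought enantiopure and is the only source of chirality. Reagents that only donate atoms (BnBr, I2, BnOH, PhNTf2, B2pin2) are given with SMILES in each step and are not numbered.

## Retrosynthetic overview

1. Final step: global O-debenzylation of a tri-O-benzyl biflavonoid.
2. The C3′–C8″ biaryl bond is disconnected to a (2S)-hesperetin-derived 3′-boronate and an 8-iodoflavone (Suzuki–Miyaura).
3. The 8-iodoflavone comes from acacetin (benzylation, C8 iodination); acacetin comes from phloroglucinol and ethyl 4-methoxybenzoylacetate, with the flavone γ-pyrone ring closed by a thermal aroylketene hetero-[4+2] annulation (Mentzer type).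
4. The boronate comes from (2S)-hesperetin (7-O-Bn, 3′-OTf, Miyaura borylation); the flavanone tricycle and its C2 stereocentre are bought and never opened.
5. Ring-formation order: the flavone γ-pyrone is the first and only ring constructed; the other five rings come intact from phloroglucinol, the anisoyl ester and hesperetin.

## Route

**Step 1**
Reactants: 1, phloroglucinol (benzene-1,3,5-triol); 2, ethyl 3-(4-methoxyphenyl)-3-oxopropanoate
Product: 3, acacetin (5,7-dihydroxy-2-(4-methoxyphenyl)-4H-chromen-4-one)
Conditions: neat, 1 : 2 = 1 : 2, microwave (open vessel), 240 °C, 10 min; triturate with Et2O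
Reagents that add atoms: none
Why: Mentzer pyrone synthesis: the β-ketoester loses EtOH to give 4-methoxybenzoylketene, which acts as a 1-oxadiene in a formal hetero-Diels–Alder addition across an enolic C=C of C3-symmetric phloroglucinol, and loss of water gives the 5,7-dihydroxyflavone as a single regioisomer with no stereocentre.

**Step 2**
Reactants: 3, acacetin
Product: 4, 5,7-bis(benzyloxy)-2-(4-methoxyphenyl)-4H-chromen-4-one
Conditions: BnBr (3 equiv), K2CO3 (4 equiv), TBAI (cat.), DMF, 80 °C
Reagents that add atoms: benzyl bromide, BrCc1ccccc1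
Why: Williamson etherification (heat and excess halide alkylate the chelated 5-OH), giving groups removable without touching OMe and, by capping 5-OH, steering the next electrophile to C8.

**Step 3**
Reactants: 4
Product: 5, 5,7-bis(benzyloxy)-8-iodo-2-(4-methoxyphenyl)-4H-chromen-4-one
Conditions: I2 (1.1 equiv), CF3CO2Ag (1.1 equiv), CH2Cl2, 0 °C → rt, dark
Reagents that add atoms: iodine, II
Why: Electrophilic aromatic iodination: in 5-O-alkylated 5,7-dioxygenated flavones ring A reacts at C8, which has one flanking OBn, in preference to C6, which sits between two.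

**Step 4**
Reactants: 6, (2S)-hesperetin ((2S)-5,7-dihydroxy-2-(3-hydroxy-4-methoxyphenyl)chroman-4-one)
Product: 7, (2S)-7-(benzyloxy)-5-hydroxy-2-(3-hydroxy-4-methoxyphenyl)chroman-4-one
Conditions: BnOH (1.05 equiv), PPh3, DIAD, THF, 0 °C → rt
Reagents that add atoms: benzyl alcohol, OCc1ccccc1
Why: Mitsunobu etherification selects the most acidic phenol (7-OH; 5-OH is chelated and 3′-OH is less acidic) without added base, so the purchased C2 stereocentre cannot epimerise through the chalcone.

**Step 5**
Reactants: 7
Product: 8, 5-[(2S)-7-(benzyloxy)-5-hydroxy-4-oxochroman-2-yl]-2-methoxyphenyl trifluoromethanesulfonate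
Conditions: PhNTf2 (1.1 equiv), Et3N, DMAP (cat.), CH2Cl2, 0 °C → rt
Reagents that add atoms: N-phenylbis(trifluoromethanesulfonimide), O=S(=O)(N(c1ccccc1)S(=O)(=O)C(F)(F)F)C(F)(F)F
Why: Phenol triflation with a mild triflyl donor: only the free 3′-OH reacts because the 5-OH is hydrogen-bonded to C4=O, and C2 is untouched.

**Step 6**
Reactants: 8
Product: 9, (2S)-7-(benzyloxy)-5-hydroxy-2-[4-methoxy-3-(4,4,5,5-tetramethyl-1,3,2-dioxaborolan-2-yl)phenyl]chroman-4-one
Conditions: B2pin2 (1.3 equiv), PdCl2(dppf)·CH2Cl2 (5 mol %), KOAc (3 equiv), 1,4-dioxane, 80 °C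
Reagents that add atoms: bis(pinacolato)diboron, CC1(C)OB(B2OC(C)(C)C(C)(C)O2)OC1(C)C
Why: Miyaura borylation of the aryl triflate with weak acetate base, which leaves the flavanone ring and its (2S) centre intact.

**Step 7**
Reactants: 5 (1.3 equiv); 9 (1.0 equiv)
Product: 10, 5,7-bis(benzyloxy)-8-{5-[(2S)-7-(benzyloxy)-5-hydroxy-4-oxochroman-2-yl]-2-methoxyphenyl}-2-(4-methoxyphenyl)-4H-chromen-4-one
Conditions: SPhos Pd G3 (5 mol %), K3PO4 (3 equiv), THF/H2O 10:1, degassed, 45 °C
Reagents that add atoms: none
Why: Suzuki–Miyaura coupling with a bulky biarylphosphine catalyst suited to the tri-ortho-substituted biaryl, run at low temperature with the 5-OH as its phenoxide (which disfavours C3 enolisation and retro-oxa-Michael opening) so the C2 configuration is retained.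

**Step 8**
Reactants: 10
Product: 11, target: 8-{5-[(2S)-5,7-dihydroxy-4-oxochroman-2-yl]-2-methoxyphenyl}-5,7-dihydroxy-2-(4-methoxyphenyl)-4H-chromen-4-one
Conditions: H2 (1 atm), 10 % Pd/C, THF/MeOH 1:1, rt
Reagents that add atoms: none
Why: Neutral hydrogenolysis removes the three benzyl ethers, while the two methyl ethers, the flavone C2=C3 bond and the (2S)-flavanone are expected to survive at 1 atm and rt.

## Compound list

1 | phloroglucinol | Oc1cc(O)cc(O)c1 | starting material
2 | ethyl 3-(4-methoxyphenyl)-3-oxopropanoate | CCOC(=O)CC(=O)c1ccc(OC)cc1 | starting material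
3 | acacetin | COc1ccc(-c2cc(=O)c3c(O)cc(O)cc3o2)cc1 | intermediate
4 | 5,7-di-O-benzylacacetin | COc1ccc(-c2cc(=O)c3c(OCc4ccccc4)cc(OCc4ccccc4)cc3o2)cc1 | intermediate
5 | 8-iodo-5,7-di-O-benzylacacetin | COc1ccc(-c2cc(=O)c3c(OCc4ccccc4)cc(OCc4ccccc4)c(I)c3o2)cc1 | intermediate
6 | (2S)-hesperetin | COc1ccc([C@@H]2CC(=O)c3c(O)cc(O)cc3O2)cc1O | starting material
7 | (2S)-7-O-benzylhesperetin | COc1ccc([C@@H]2CC(=O)c3c(O)cc(OCc4ccccc4)cc3O2)cc1O | intermediate
8 | (2S)-7-O-benzylhesperetin 3′-triflate | COc1ccc([C@@H]2CC(=O)c3c(O)cc(OCc4ccccc4)cc3O2)cc1OS(=O)(=O)C(F)(F)F | intermediate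
9 | (2S)-7-O-benzyl-3′-deoxy-3′-(pinacolboryl)hesperetin | COc1ccc([C@@H]2CC(=O)c3c(O)cc(OCc4ccccc4)cc3O2)cc1B1OC(C)(C)C(C)(C)O1 | intermediate
10 | tri-O-benzyl-(2S)-2,3-dihydro-4′,4‴-di-O-methylamentoflavone | COc1ccc(-c2cc(=O)c3c(OCc4ccccc4)cc(OCc4ccccc4)c(-c4cc([C@@H]5CC(=O)c6c(O)cc(OCc7ccccc7)cc6O5)ccc4OC)c3o2)cc1 | intermediate
11 | (2S)-2,3-dihydro-4′,4‴-di-O-methylamentoflavone | COc1ccc(-c2cc(=O)c3c(O)cc(O)c(-c4cc([C@@H]5CC(=O)c6c(O)cc(O)cc6O5)ccc4OC)c3o2)cc1 | target

## Summary

**Total steps:** 8.
**Longest linear sequence:** 5 steps (6 → 7 → 8 → 9 → 10 → 11; the flavone branch 1/2 → 3 → 4 → 5 → 10 → 11 is also 5).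

**Three steps most likely to fail, with fallbacks:**

- **Step 7 (hindered Suzuki; base-induced racemisation via chalcone).** Fallback: carry the flavanone through the coupling at the flavan-4-ol oxidation level (NaBH4 on 8, O-TBS), so no enolisable ketone is present during the basic Pd step. Afterwards TBAF and Dess–Martin oxidation restore the flavanone before debenzylation.
- **Step 3 (C8 versus C6 iodination).** Fallback: fix the iodine before the pyrone exists. Iodinate 2-hydroxy-4,6-bis(benzyloxy)acetophenone ortho to its only free OH, then build the flavone by aroylation, Baker–Venkataraman rearrangement and acid cyclodehydration; closure through that OH forces iodine to C8.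
- **Step 8 (over-reduction of the flavone C2=C3 bond or hydrogenolysis of the benzylic C2–O1 bond).** Fallback: change the protecting-group plan to MOM ethers (MOMCl in place of the benzylations in steps 2 and 4) and finish with a mild acidic global deprotection (HCl/MeOH) instead of a reductive one.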